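**Retrosynthetic overview**
1. Key C–C disconnection at C6–C7 of the acyl chain. A C6 primary alkyl bromide is joined to the carbonyl carbon of a C22 aldehyde, which is used with reversed polarity as an alkyl-carbanion equivalent (its N–H hydrazone). N2 leaves tracelessly, so no ketone or thioacetal has to be removed afterwards.
2. The ester C–O bond is made first, not last: 2-phenylethyl 6-bromohexanoate comes from 6-bromohexanoic acid and 2-phenylethanol.
3. Docosanal comes from 1-docosanol (behenyl alcohol) by oxidation.
4. No ring is formed. The phenyl ring arrives intact in 2-phenylethanol.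

**Assumption:** the target has no stereocentre and no C=C bond, so it is one achiral compound and no enantiocontrol is needed.

**Route**

Step 1
Reactants: 1 6-bromohexanoic acid; 2 2-phenylethanol
Product: 3 2-phenylethyl 6-bromohexanoate
Conditions: TsOH·H2O (5 mol %), toluene, reflux (Dean–Stark), 4 h; NaHCO3 wash, short silica plug
Reagents that add atoms: none
Why: Fischer esterification is driven to completion by azeotropic removal of water, the primary C–Br bond is inert to TsOH in toluene, and no stereocentre is created.

Step 2
Reactants: 4 1-docosanol
Product: 5 docosanal
Conditions: IBX (2 equiv), EtOAc, 80 °C, 3 h; filter warm, concentrate, use fresh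
Reagents that add atoms: none
Why: IBX oxidation (hypervalent-iodine dehydrogenation of a primary alcohol) stops at the aldehyde in non-aqueous EtOAc, hot EtOAc dissolves the waxy alcohol, the insoluble iodine by-product is filtered off, and no stereocentre is created.

Step 3
Reactants: 5 docosanal; 6 hydrazine monohydrate; 3 2-phenylethyl 6-bromohexanoate
Product: 9 2-phenylethyl octacosanoate (target), via docosanal hydrazone 7 (not isolated), via 7-diazenyl ester 8 (not isolated)
Conditions: 5 (1.5 equiv), 6 (1.55 equiv), THF, Na2SO4, 40 °C, 1 h, decant under Ar; then 3 (1.0 equiv), Ni(cod)2 (10 mol %), PMe3 (40 mol %), K3PO4 (2 equiv), degassed THF, 60 °C, 16 h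
Reagents that add atoms: none
Why: Proposed new method: hydrazone 7 turns the normally electrophilic aldehyde carbon of 5 into an alkyl-carbanion (d1) equivalent – Ni(0) adds oxidatively (single-electron pathway) to the C–Br bond of 3, phosphate-assisted N-metalation of 7 gives an aza-allyl-type Ni(II) hydrazonide that couples through carbon by reductive elimination to monoalkyl diazene 8, and irreversible Wolff–Kishner-type loss of N2 from 8 leaves the new C6–C7 CH2–CH2 bond, so two carbons that are both natively electrophilic are joined; the closest known reaction types are the Ni(0)/phosphine-catalysed cross-coupling of aryl aldehyde hydrazones with unactivated alkyl halides and the Ru-catalysed additions of aliphatic aldehyde hydrazones as carbanion equivalents, the extension here being the all-aliphatic partner pair, while the alkyl ester tolerates K3PO4/THF and the transient C7 stereocentre of 8 ends as CH2.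

**Compound list**
1 | 6-bromohexanoic acid | OC(=O)CCCCCBr | starting material
2 | 2-phenylethanol | OCCc1ccccc1 | starting material
3 | 2-phenylethyl 6-bromohexanoate | BrCCCCCC(=O)OCCc1ccccc1 | intermediate
4 | 1-docosanol (behenyl alcohol) | CCCCCCCCCCCCCCCCCCCCCCO | starting material
5 | docosanal | CCCCCCCCCCCCCCCCCCCCCC=O | intermediate
6 | hydrazine monohydrate | NN.O | starting material
7 | docosanal hydrazone, (E)-docosylidenehydrazine (not isolated) | CCCCCCCCCCCCCCCCCCCCC/C=N/N | intermediate
8 | 2-phenylethyl 7-diazenyloctacosanoate (racemic, transient, not isolated) | CCCCCCCCCCCCCCCCCCCCCC(CCCCCC(=O)OCCc1ccccc1)N=N | intermediate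
9 | 2-phenylethyl octacosanoate (phenylethyl n-octacosanoate, achiral) | CCCCCCCCCCCCCCCCCCCCCCCCCCCC(=O)OCCc1ccccc1 | target

**Total step count:** 3
**Longest linear sequence:** 2 (4 → 5 → 9, or 1 → 3 → 9)

**Steps most likely to fail, with fallbacks**

Step 3 is most at risk. An aliphatic N–H hydrazone can be N-alkylated by 3, can disproportionate to the azine, or can simply be reduced to docosane. The alkyl–nickel species can also undergo β-hydride elimination. The fallback sets out from 5 and comes back to the route at 9, and it replaces catalysis by a stoichiometric, metal-free azo-anion alkylation.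
- Compound 5 is condensed with tritylhydrazine (THF/EtOH, cat. AcOH, rt) to give docosanal N-tritylhydrazone F1.
- LDA (THF, −78 °C) converts F1 into its lithium azo-anion. Because the trityl group blocks nitrogen, the anion is alkylated at carbon by 3 (DMPU, −78 to 0 °C). This gives 2-phenylethyl 7-(trityldiazenyl)octacosanoate F2.
- On warming to room temperature with excess EtSH, F2 loses N2 and the trityl radical homolytically. The C7 radical takes a hydrogen atom from the thiol and delivers 9.

Step 2 is next. The waxy aldehyde oxidises in air and trimerises on storage, and traces of docosanoic acid would poison the Ni(0) catalyst. The fallback sets out from 4 and comes back at 5, and it replaces dehydrogenation by substitution followed by elimination.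
- Compound 4 is heated with 48 % HBr and cat. H2SO4 (reflux) to give 1-bromodocosane F3. This is a storable solid that can also be bought.
- F3 is converted just before use by an iodide-assisted Kornblum oxidation (cat. NaI, NaHCO3, DMSO, 115 °C) into 5.

Step 1 is least at risk. Possible problems are incomplete conversion, or leftover acid and alcohol that are hard to remove from the oily bromo ester. The fallback sets out from 2 and comes back at 3, and it installs the bromide last.
- Compound 2 (3 equiv) opens ε-caprolactone by acid-catalysed transesterification (cat. TsOH, 80 °C; excess 2 is distilled off). This gives 2-phenylethyl 6-hydroxyhexanoate F4.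
- An Appel reaction (CBr4, PPh3, CH2Cl2, 0 °C) converts F4 into 3.

**Further compounds**
F1 | step 3 | docosanal N-tritylhydrazone | CCCCCCCCCCCCCCCCCCCCC/C=N/NC(c1ccccc1)(c1ccccc1)c1ccccc1
F2 | step 3 | 2-phenylethyl 7-[(E)-trityldiazenyl]octacosanoate (racemic) | CCCCCCCCCCCCCCCCCCCCCC(CCCCCC(=O)OCCc1ccccc1)/N=N/C(c1ccccc1)(c1ccccc1)c1ccccc1
F3 | step 2 | 1-bromodocosane | CCCCCCCCCCCCCCCCCCCCCCBr
F4 | step 1 | 2-phenylethyl 6-hydroxyhexanoate | OCCCCCC(=O)OCCc1ccccc1
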